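## Retrosynthetic overview

1. The target comes from its 5‑triethylsilyl derivative by protodesilylation; the silyl group is a traceless control element for the position of the allyl group.
2. The benzene ring of the benzodioxane and the 1,4‑dioxane ring form together in one Rh‑catalysed [2+2+2] cyclotrimerisation of a chiral 1,7‑diyne (a bis‑alkynyl ether of an erythro 1‑aryl‑propane‑1,2‑diol) with pent‑1‑en‑4‑yne; the trimethoxyphenyl ring is bought.
3. The diyne comes from two O‑alkynylations at different stages: a (Z)‑2‑chlorovinyl ether from (Z)‑1,2‑dichloroethene becomes the Et3Si‑capped alkyne on the CH(CH3)–O oxygen, and a Greene trichloroethylene sequence gives the terminal alkyne on the benzylic oxygen.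
4. The C–CH3 stereocentre comes from (S)‑lactamide (chiral pool); the benzylic stereocentre comes from a catalyst‑controlled (CBS) reduction of the aryl ketone made from the lactamide and an aryllithium.
5. Ring order: no ring is made before step 5; there the arene and the dioxane close in the same operation.

Assumption: the SMILES is read as the cis isomer, (2S,3R)‑2‑methyl‑6‑(prop‑2‑en‑1‑yl)‑3‑(3,4,5‑trimethoxyphenyl)‑2,3‑dihydro‑1,4‑benzodioxine (aryl‑bearing carbon R, methyl‑bearing carbon S); the five starting materials are taken as catalogue compounds.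

## Route

Step 1
Reactants: 1 (2S)-2-hydroxy-N,N-dimethylpropanamide; 2 (Z)-1,2-dichloroethene
Product: 4 (2S)-2-{[(Z)-2-chloroethenyl]oxy}-N,N-dimethylpropanamide, via chloroacetylene 3 (not isolated)
Conditions: KH (1.05 equiv), THF, 0 °C; 2 (1.2 equiv), 0 to 20 °C, under Ar
Reagents that add atoms: none
Why: Proposed new method: the potassium alkoxide of 1 dehydrochlorinates 2 by anti‑E2 to chloroacetylene 3 (kept in solution under argon), adds anti to its CH terminus, and the α‑chlorovinyl anion is protonated by 1, giving the (Z)‑2‑chlorovinyl ether without touching the tertiary amide or the lactate stereocentre; the closest known reaction types are the elimination–addition of thiolates with cis‑1,2‑dichloroethene via chloroacetylene and the KH/trichloroethylene dichlorovinylation of alkoxides, and the monochloro ether is chosen because its vinylic hydrogens are too weakly acidic to quench the aryllithium of step 2.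

Step 2
Reactants: 4 (2S)-2-{[(Z)-2-chloroethenyl]oxy}-N,N-dimethylpropanamide; 5 5-bromo-1,2,3-trimethoxybenzene
Product: 11 (2S)-2-{[(triethylsilyl)ethynyl]oxy}-1-(3,4,5-trimethoxyphenyl)propan-1-one, via aryllithium 6 (not isolated), via lithium hemiaminal alkoxide 7 (not isolated), via ethynyl ether adduct 8 (not isolated), via lithium acetylide adduct 9 (not isolated), via C-silyl adduct 10 (not isolated)
Conditions: 5, n-BuLi (1.05 equiv), THF, −78 °C; 4, −78 °C; LDA (2.3 equiv), −78 to −40 °C; Et3SiCl (2.5 equiv), −78 to −40 °C; pH 7 buffer, 0 °C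
Reagents that add atoms: chlorotriethylsilane, CC[Si](Cl)(CC)CC
Why: Proposed new method: aryllithium 6 (Br–Li exchange) adds once to the dimethylamide to give the stable tetrahedral alkoxide 7, which masks the ketone and its acidic α‑H while LDA converts the (Z)‑2‑chlorovinyl ether by anti‑E2 into ethynyl ether 8 and deprotonates it to acetylide 9, Et3SiCl caps the acetylide carbon, and the ketone is released only on buffered work‑up so that the (S) centre cannot epimerise; the closest known reaction types are the tertiary‑amide ketone synthesis with in‑situ protection as an α‑amino alkoxide and the amide‑base conversion of (Z)‑2‑halovinyl ethers into metal alkynyl ethers followed by C‑silylation.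

Step 3
Reactants: 11 (2S)-2-{[(triethylsilyl)ethynyl]oxy}-1-(3,4,5-trimethoxyphenyl)propan-1-one
Product: 12 (1R,2S)-2-{[(triethylsilyl)ethynyl]oxy}-1-(3,4,5-trimethoxyphenyl)propan-1-ol
Conditions: (R)-Me-CBS (0.3 equiv), catecholborane (1.8 equiv), toluene, −78 °C; MeOH, then aqueous work-up
Reagents that add atoms: none
Why: Corey–Bakshi–Shibata reduction in which the (R)-oxazaborolidine (aryl as the large group) sets the new carbinol centre as (1R), anti (erythro) to the fixed (2S) centre, under catalyst control because the non‑chelating alkynyloxy group would otherwise favour the Felkin (syn) alcohol; catecholborane does not hydroborate the silyl alkynyl ether at −78 °C and the minor syn epimer is removed by chromatography.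

Step 4
Reactants: 12 (1R,2S)-2-{[(triethylsilyl)ethynyl]oxy}-1-(3,4,5-trimethoxyphenyl)propan-1-ol; 13 trichloroethylene
Product: 18 5-[(1R,2S)-1-(ethynyloxy)-2-{[(triethylsilyl)ethynyl]oxy}propyl]-1,2,3-trimethoxybenzene, via dichloroacetylene 14 (not isolated), via dichlorovinyl ether 15 (not isolated), via chloroalkynyl ether 16 (not isolated), via lithium acetylide 17 (not isolated)
Conditions: KH (1.3 equiv), THF, 0 °C; 13 (1.2 equiv), 0 to 20 °C; n-BuLi (2.5 equiv), −78 to −40 °C; H2O, −78 °C; used at once, kept at or below 20 °C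
Reagents that add atoms: none
Why: Complete Greene alkynyl ether synthesis in one flask (the alkoxide dehydrochlorinates 13 to 14 and adds to it anti to give 15, n‑BuLi eliminates HCl to 16 and exchanges Cl for Li to 17, water protonates), with retention at C1 because the benzylic C–O bond is never broken and with the Et3Si cap keeping the other alkyne terminus blocked and differentiated.

Step 5
Reactants: 18 5-[(1R,2S)-1-(ethynyloxy)-2-{[(triethylsilyl)ethynyl]oxy}propyl]-1,2,3-trimethoxybenzene; 19 pent-1-en-4-yne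
Product: 20 (2R,3S)-3-methyl-7-(prop-2-en-1-yl)-5-(triethylsilyl)-2-(3,4,5-trimethoxyphenyl)-2,3-dihydro-1,4-benzodioxine
Conditions: [Rh(cod)2]BF4/rac-BINAP (5 mol %, H2-activated), CH2Cl2, 20 °C, 19 (3 equiv), slow addition of 18
Reagents that add atoms: none
Why: Proposed new method: Rh(I)-catalysed [2+2+2] alkyne cyclotrimerisation in which oxidative coupling of the two tethered alkynyl‑ether alkynes gives a rhodacyclopentadiene and thereby the C4a–C8a bond that closes the 1,4‑dioxane ring, and insertion of 19 closes the benzene ring in the same operation, the alkyne inserting with its CH2 substituent away from the Et3Si‑bearing carbon so that the allyl group ends up meta to silicon (para to the ring oxygen on the CH(CH3) side), while both stereocentres are spectators and the erythro diyne gives the cis ring; the closest known reaction types are Rh‑catalysed [2+2+2] reactions of heteroatom‑tethered 1,6‑ and 1,7‑diynes (ynamide and aryl ynol ether diynes) with terminal alkynes, which are meta‑selective when one diyne terminus is substituted.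

Step 6
Reactants: 20 (2R,3S)-3-methyl-7-(prop-2-en-1-yl)-5-(triethylsilyl)-2-(3,4,5-trimethoxyphenyl)-2,3-dihydro-1,4-benzodioxine
Product: 21 (2S,3R)-2-methyl-6-(prop-2-en-1-yl)-3-(3,4,5-trimethoxyphenyl)-2,3-dihydro-1,4-benzodioxine
Conditions: CF3CO2H (5 equiv), CH2Cl2, 0 °C; aq NaHCO3
Reagents that add atoms: none
Why: Ipso‑protodesilylation (electrophilic aromatic substitution at the silicon‑bearing carbon, activated by the ortho ring oxygen and β‑silyl stabilisation), fast enough at 0 °C that neither the allyl group nor the benzylic C–O bond (cis to trans epimerisation) is affected.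

## Compound list

1 | (2S)-2-hydroxy-N,N-dimethylpropanamide [(S)-N,N-dimethyllactamide] | C[C@H](O)C(=O)N(C)C | starting material
2 | (Z)-1,2-dichloroethene | Cl/C=C\Cl | starting material
3 | chloroacetylene (chloroethyne) | ClC#C | intermediate (not isolated)
4 | (2S)-2-{[(Z)-2-chloroethenyl]oxy}-N,N-dimethylpropanamide | C[C@H](O/C=C\Cl)C(=O)N(C)C | intermediate
5 | 5-bromo-1,2,3-trimethoxybenzene | COc1cc(Br)cc(OC)c1OC | starting material
6 | (3,4,5-trimethoxyphenyl)lithium | [Li]c1cc(OC)c(OC)c(OC)c1 | intermediate (not isolated)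
7 | lithium (2S)-2-{[(Z)-2-chloroethenyl]oxy}-1-(dimethylamino)-1-(3,4,5-trimethoxyphenyl)propan-1-olate (both C1 epimers) | C[C@H](O/C=C\Cl)C(O[Li])(N(C)C)c1cc(OC)c(OC)c(OC)c1 | intermediate (not isolated)
8 | lithium (2S)-1-(dimethylamino)-2-(ethynyloxy)-1-(3,4,5-trimethoxyphenyl)propan-1-olate | C[C@H](OC#C)C(O[Li])(N(C)C)c1cc(OC)c(OC)c(OC)c1 | intermediate (not isolated)
9 | lithium (2S)-1-(dimethylamino)-2-[(lithioethynyl)oxy]-1-(3,4,5-trimethoxyphenyl)propan-1-olate | C[C@H](OC#C[Li])C(O[Li])(N(C)C)c1cc(OC)c(OC)c(OC)c1 | intermediate (not isolated)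
10 | lithium (2S)-1-(dimethylamino)-2-{[(triethylsilyl)ethynyl]oxy}-1-(3,4,5-trimethoxyphenyl)propan-1-olate | C[C@H](OC#C[Si](CC)(CC)CC)C(O[Li])(N(C)C)c1cc(OC)c(OC)c(OC)c1 | intermediate (not isolated)
11 | (2S)-2-{[(triethylsilyl)ethynyl]oxy}-1-(3,4,5-trimethoxyphenyl)propan-1-one | C[C@H](OC#C[Si](CC)(CC)CC)C(=O)c1cc(OC)c(OC)c(OC)c1 | intermediate
12 | (1R,2S)-2-{[(triethylsilyl)ethynyl]oxy}-1-(3,4,5-trimethoxyphenyl)propan-1-ol | O[C@H](c1cc(OC)c(OC)c(OC)c1)[C@H](C)OC#C[Si](CC)(CC)CC | intermediate
13 | trichloroethylene | ClC=C(Cl)Cl | starting material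
14 | dichloroacetylene | ClC#CCl | intermediate (not isolated)
15 | 5-[(1R,2S)-1-{[(E)-1,2-dichloroethenyl]oxy}-2-{[(triethylsilyl)ethynyl]oxy}propyl]-1,2,3-trimethoxybenzene | Cl/C=C(Cl)\O[C@H](c1cc(OC)c(OC)c(OC)c1)[C@H](C)OC#C[Si](CC)(CC)CC | intermediate (not isolated)
16 | 5-[(1R,2S)-1-[(chloroethynyl)oxy]-2-{[(triethylsilyl)ethynyl]oxy}propyl]-1,2,3-trimethoxybenzene | ClC#CO[C@H](c1cc(OC)c(OC)c(OC)c1)[C@H](C)OC#C[Si](CC)(CC)CC | intermediate (not isolated)
17 | [2-({(1R,2S)-2-{[(triethylsilyl)ethynyl]oxy}-1-(3,4,5-trimethoxyphenyl)propyl}oxy)ethynyl]lithium | [Li]C#CO[C@H](c1cc(OC)c(OC)c(OC)c1)[C@H](C)OC#C[Si](CC)(CC)CC | intermediate (not isolated)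
18 | 5-[(1R,2S)-1-(ethynyloxy)-2-{[(triethylsilyl)ethynyl]oxy}propyl]-1,2,3-trimethoxybenzene | C#CO[C@H](c1cc(OC)c(OC)c(OC)c1)[C@H](C)OC#C[Si](CC)(CC)CC | intermediate
19 | pent-1-en-4-yne | C=CCC#C | starting material
20 | (2R,3S)-3-methyl-7-(prop-2-en-1-yl)-5-(triethylsilyl)-2-(3,4,5-trimethoxyphenyl)-2,3-dihydro-1,4-benzodioxine (cis) | C=CCc1cc([Si](CC)(CC)CC)c2c(c1)O[C@H](c1cc(OC)c(OC)c(OC)c1)[C@H](C)O2 | intermediate
21 | (2S,3R)-2-methyl-6-(prop-2-en-1-yl)-3-(3,4,5-trimethoxyphenyl)-2,3-dihydro-1,4-benzodioxine (cis; CNP0000093.1) | C=CCc1ccc2c(c1)O[C@H](c1cc(OC)c(OC)c(OC)c1)[C@H](C)O2 | target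

## Step count and risk

Total step count: 6. Longest linear sequence: 6 steps (1 → 4 → 11 → 12 → 18 → 20 → 21); 5 enters in step 2, 13 in step 4 and 19 in step 5.

Steps most likely to fail:

Step 5 (the ring‑forming key step). The risks are the sensitivity of the terminal alkynyl ether towards the cationic Rh centre, participation or allyl‑to‑propenyl isomerisation of the 1,4‑enyne partner, and incomplete meta selectivity. The fallback sets out from 18 and comes back at 20. Diyne 18 is cyclotrimerised with 2‑ethynyl‑4,4,5,5‑tetramethyl‑1,3,2‑dioxaborolane in place of 19 (neutral RhCl(PPh3)3 or Cp*RuCl(cod), 20 °C). This gives the arylboronate (2R,3S)‑3‑methyl‑7‑(4,4,5,5‑tetramethyl‑1,3,2‑dioxaborolan‑2‑yl)‑5‑(triethylsilyl)‑2‑(3,4,5‑trimethoxyphenyl)‑2,3‑dihydro‑1,4‑benzodioxine F1; the bulkier boryl group reinforces the meta orientation and no alkene is present during the cycloaddition. The allyl group is then introduced by Suzuki–Miyaura coupling of F1 with allyl bromide (Pd(PPh3)4, CsF, THF), which delivers 20 for step 6.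

Step 4. The risks are that the potassium alkoxide of 12 sits next to the silyl alkynyl ether (5‑exo addition to the alkyne, or attack at silicon) and that the benzylic alkynyl ether is thermally labile. The fallback sets out from 12 and comes back at lithium acetylide 17, and so at 18; it never generates the alkoxide. Alcohol 12 is formylated under neutral conditions (acetic formic anhydride, pyridine, 0 °C) to the formate (1R,2S)‑2‑{[(triethylsilyl)ethynyl]oxy}‑1‑(3,4,5‑trimethoxyphenyl)propyl formate F2. Dibromomethylenation of the formate carbonyl (CBr4, PPh3, CH2Cl2) gives the dibromovinyl ether 5‑[(1R,2S)‑1‑[(2,2‑dibromoethenyl)oxy]‑2‑{[(triethylsilyl)ethynyl]oxy}propyl]‑1,2,3‑trimethoxybenzene F3. n‑BuLi (2.1 equiv, −78 °C; Br–Li exchange, loss of LiBr with 1,2‑H shift, deprotonation) then converts F3 into 17, which is quenched with water to 18 as in step 4.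

Step 2. The risk is that several organometallic events are stacked in one flask: the aryllithium may attack the chlorovinyl ether instead of the amide, or adduct 7 may collapse before silylation. The fallback sets out from 4 and comes back at 12, so that 11 is bypassed. Amide 4 is treated with aryllithium 6 only, and adduct 7 is quenched cold to isolate the ketone (2S)‑2‑{[(Z)‑2‑chloroethenyl]oxy}‑1‑(3,4,5‑trimethoxyphenyl)propan‑1‑one F4. CBS reduction as in step 3 gives the alcohol (1R,2S)‑2‑{[(Z)‑2‑chloroethenyl]oxy}‑1‑(3,4,5‑trimethoxyphenyl)propan‑1‑ol F5. The hydroxyl is capped (Me3SiCl, imidazole) as the silyl ether {[(1R,2S)‑2‑{[(Z)‑2‑chloroethenyl]oxy}‑1‑(3,4,5‑trimethoxyphenyl)propyl]oxy}trimethylsilane F6. LDA (2.3 equiv, −78 to −40 °C) takes F6 in the flask through the ethynyl ether {[(1R,2S)‑2‑(ethynyloxy)‑1‑(3,4,5‑trimethoxyphenyl)propyl]oxy}trimethylsilane F7 to its lithium acetylide [2‑({(1S,2R)‑1‑methyl‑2‑(3,4,5‑trimethoxyphenyl)‑2‑[(trimethylsilyl)oxy]ethyl}oxy)ethynyl]lithium F8. Et3SiCl then gives trimethyl{[(1R,2S)‑2‑{[(triethylsilyl)ethynyl]oxy}‑1‑(3,4,5‑trimethoxyphenyl)propyl]oxy}silane F9. K2CO3 in MeOH at 0 °C removes only the O–SiMe3 group and returns 12.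

## Further compounds

F1 | step 5 | (2R,3S)-3-methyl-7-(4,4,5,5-tetramethyl-1,3,2-dioxaborolan-2-yl)-5-(triethylsilyl)-2-(3,4,5-trimethoxyphenyl)-2,3-dihydro-1,4-benzodioxine | CC1(C)OB(OC1(C)C)c1cc([Si](CC)(CC)CC)c2c(c1)O[C@H](c1cc(OC)c(OC)c(OC)c1)[C@H](C)O2
F2 | step 4 | (1R,2S)-2-{[(triethylsilyl)ethynyl]oxy}-1-(3,4,5-trimethoxyphenyl)propyl formate | O=CO[C@H](c1cc(OC)c(OC)c(OC)c1)[C@H](C)OC#C[Si](CC)(CC)CC
F3 | step 4 | 5-[(1R,2S)-1-[(2,2-dibromoethenyl)oxy]-2-{[(triethylsilyl)ethynyl]oxy}propyl]-1,2,3-trimethoxybenzene | BrC(Br)=CO[C@H](c1cc(OC)c(OC)c(OC)c1)[C@H](C)OC#C[Si](CC)(CC)CC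
F4 | step 2 | (2S)-2-{[(Z)-2-chloroethenyl]oxy}-1-(3,4,5-trimethoxyphenyl)propan-1-one | C[C@H](O/C=C\Cl)C(=O)c1cc(OC)c(OC)c(OC)c1
F5 | step 2 | (1R,2S)-2-{[(Z)-2-chloroethenyl]oxy}-1-(3,4,5-trimethoxyphenyl)propan-1-ol | O[C@H](c1cc(OC)c(OC)c(OC)c1)[C@H](C)O/C=C\Cl
F6 | step 2 | {[(1R,2S)-2-{[(Z)-2-chloroethenyl]oxy}-1-(3,4,5-trimethoxyphenyl)propyl]oxy}trimethylsilane | C[Si](C)(C)O[C@H](c1cc(OC)c(OC)c(OC)c1)[C@H](C)O/C=C\Cl
F7 | step 2 | {[(1R,2S)-2-(ethynyloxy)-1-(3,4,5-trimethoxyphenyl)propyl]oxy}trimethylsilane | C[Si](C)(C)O[C@H](c1cc(OC)c(OC)c(OC)c1)[C@H](C)OC#C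
F8 | step 2 | [2-({(1S,2R)-1-methyl-2-(3,4,5-trimethoxyphenyl)-2-[(trimethylsilyl)oxy]ethyl}oxy)ethynyl]lithium | C[Si](C)(C)O[C@H](c1cc(OC)c(OC)c(OC)c1)[C@H](C)OC#C[Li]
F9 | step 2 | trimethyl{[(1R,2S)-2-{[(triethylsilyl)ethynyl]oxy}-1-(3,4,5-trimethoxyphenyl)propyl]oxy}silane | C[Si](C)(C)O[C@H](c1cc(OC)c(OC)c(OC)c1)[C@H](C)OC#C[Si](CC)(CC)CC
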